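**Retrosynthetic overview**
1. Target ⇒ its O-acetate without the allyl group. The C7 allyl goes on last, by C–H borylation and allyl coupling at the only unhindered C–H of ring A, then the acetate is removed.
2. Dioxane ring ⇒ five-membered catechol acetal (4-methoxy-2-methyl-1,3-benzodioxole) + aryl carbene. A one-carbon ring expansion (O-ylide, then 1,2-shift of the acetal carbon from O to C) forms C2–C3 and both stereocenters under catalyst control.
3. Aryl carbene ⇒ N-sulfonylhydrazone of O-acetylsyringaldehyde ⇒ syringaldehyde ⇒ p-cresol (bromination/side-chain oxidation, then methoxylation).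
4. Acetal ⇒ catechol + acetaldehyde dimethyl acetal; the third oxygen comes from ortho-lithiation/oxidation/methylation.
5. Ring order: both benzene rings are bought; the dioxole ring is closed first (step 5) and expanded to the dioxane ring (step 7).

Assumption: the absolute sense of induction of the chiral catalyst in step 7 cannot be predicted; the route is written for the ligand enantiomer that gives the (2R,3R) series.

**Step 1**
Reactants: 1 4-methylphenol (p-cresol)
Product: 4 3,5-dibromo-4-hydroxybenzaldehyde, via dibromocresol 2 (not isolated), via benzal bromide 3 (not isolated)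
Conditions: Br2 (2.0 equiv), o-dichlorobenzene, 35 °C; Br2 (2.1 equiv), 150–160 °C; H2O, 100 °C
Reagents that add atoms: bromine, BrBr; water, O
Why: Electrophilic aromatic bromination at both positions ortho to the hydroxyl group is followed at high temperature by side-chain dibromination of the para methyl group and hydrolysis of the benzal bromide to the aldehyde, a one-pot sequence run on scale for this compound.

**Step 2**
Reactants: 4 3,5-dibromo-4-hydroxybenzaldehyde
Product: 5 4-hydroxy-3,5-dimethoxybenzaldehyde (syringaldehyde)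
Conditions: NaOMe (5 equiv), CuCl (20 mol %), DMF/MeOH, 110 °C; aq. HCl work-up
Reagents that add atoms: sodium methoxide, C[O-].[Na+]
Why: CuCl-catalysed Ullmann-type methoxylation replaces both bromides ortho to the phenolate and leaves the aldehyde untouched, a long-established conversion of this substrate.

**Step 3**
Reactants: 5 syringaldehyde
Product: 6 4-formyl-2,6-dimethoxyphenyl acetate
Conditions: Ac2O, pyridine, DMAP (cat.), CH2Cl2, rt
Reagents that add atoms: acetic anhydride, CC(=O)OC(C)=O
Why: O-acetylation masks the phenol, which would otherwise quench the carbene by O–H insertion and turn the diazo compound into a quinone methide, and it makes the later aryl carbene more electrophilic.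

**Step 4**
Reactants: 6 4-formyl-2,6-dimethoxyphenyl acetate
Product: 7 (E)-N'-(4-acetoxy-3,5-dimethoxybenzylidene)-2-(trifluoromethyl)benzenesulfonohydrazide
Conditions: 2-(CF3)C6H4SO2NHNH2 (1.05 equiv), MeOH, rt
Reagents that add atoms: 2-(trifluoromethyl)benzenesulfonohydrazide, NNS(=O)(=O)c1ccccc1C(F)(F)F
Why: Condensation of the aldehyde with the sulfonyl hydrazide gives the crystalline N-sulfonylhydrazone (Bamford–Stevens diazo precursor), and the ortho-CF3 sulfonyl group allows diazo release below 0 °C.

**Step 5**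
Reactants: 8 benzene-1,2-diol (catechol); 9 1,1-dimethoxyethane
Product: 10 2-methyl-1,3-benzodioxole
Conditions: p-TsOH·H2O (2 mol %), toluene, reflux, MeOH removed (4 Å MS)
Reagents that add atoms: none
Why: Acid-catalysed transacetalisation, driven by removal of methanol, closes the five-membered catechol acetal.

**Step 6**
Reactants: 10 2-methyl-1,3-benzodioxole
Product: 14 4-methoxy-2-methyl-1,3-benzodioxole (racemic), via aryllithium 11 (not isolated), via boronate 12 (not isolated), via phenol 13 (not isolated)
Conditions: s-BuLi, TMEDA, THF, −78 °C; B(OMe)3, −78 °C → rt; H2O2, aq. NaOH, 0 °C → rt; Na2SO3; Me2SO4, 40 °C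
Reagents that add atoms: hydrogen peroxide, OO; dimethyl sulfate, COS(=O)(=O)OC; trimethyl borate, COB(OC)OC (boron only in 12); s-BuLi, CCC(C)[Li] (lithium only in 11)
Why: Directed ortho-lithiation takes the acidic C–H next to the dioxole oxygen, the borate is oxidised to the phenolate (C–B to C–O at the same position) and this is methylated in the same alkaline pot (Williamson ether synthesis); the acetal carbon stays racemic, which does not matter later.

**Step 7**
Reactants: 7 (E)-N'-(4-acetoxy-3,5-dimethoxybenzylidene)-2-(trifluoromethyl)benzenesulfonohydrazide; 14 4-methoxy-2-methyl-1,3-benzodioxole (3 equiv, excess recovered)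
Product: 16 4-[(2R,3R)-5-methoxy-3-methyl-2,3-dihydro-1,4-benzodioxin-2-yl]-2,6-dimethoxyphenyl acetate, via aryldiazomethane 15 (not isolated)
Conditions: NaH (1.5 equiv), Rh2(TCPTTL)4 (2 mol %; the divalent rhodium carboxylate dimer of N-tetrachlorophthaloyl-tert-leucine, its enantiomer chosen for the (2R,3R) product), 4 Å MS, CH2Cl2, −40 → 0 °C, slow warming
Reagents that add atoms: none
Why: Proposed new method: the hydrazone salt releases diazo compound 15 below 0 °C; the electrophilic carbene on Rh2(TCPTTL)4 is attacked by the less hindered acetal oxygen O1 of 14 (O3 is flanked and inductively deactivated by the 4-OMe group); the metal-bound oxonium ylide opens at its O1–C2 acetal bond to an aryloxocarbenium/benzyl zwitterion, which erases the stereocenter of racemic 14; C–C bond formation in the chiral carboxylate pocket then closes the six-membered ring through a chair-like transition state with aryl and methyl pseudo-equatorial, so the catalyst sets C2, the ring closure sets C3 trans to it, and the acetal carbon has moved from O to C in a stepwise [1,2]-Stevens ring expansion; the closest known reactions are the oxonium-ylide ring expansions of 1,3-dioxolanes to 1,4-dioxanes and of oxetanes to tetrahydrofurans with acceptor diazo compounds, not yet shown for 1,3-benzodioxoles, for donor aryl carbenes or enantioselectively on acetals.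

**Step 8**
Reactants: 16 4-[(2R,3R)-5-methoxy-3-methyl-2,3-dihydro-1,4-benzodioxin-2-yl]-2,6-dimethoxyphenyl acetate; 17 allyl bromide
Product: 20 4-[(2R,3R)-7-allyl-5-methoxy-3-methyl-2,3-dihydro-1,4-benzodioxin-2-yl]-2,6-dimethoxyphenol (target), via arylboronate 18 (not isolated), via allylated acetate 19 (not isolated)
Conditions: [Ir(OMe)(cod)]2 (1.5 mol %), dtbpy (3 mol %), B2pin2 (1.0 equiv), THF, 80 °C; evaporate; Pd(PPh3)4 (5 mol %), 17 (1.5 equiv), CsF (3 equiv), THF, 65 °C; evaporate; K2CO3, MeOH, 0 °C → rt
Reagents that add atoms: bis(pinacolato)diboron, CC1(C)OB(OC1(C)C)B1OC(C)(C)C(C)(C)O1 (boron only in 18)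
Why: C–H borylation with [Ir(OMe)(cod)]2/dtbpy is sterically controlled and goes to C7, the only aromatic C–H without an ortho substituent; Suzuki–Miyaura coupling of the boronate with allyl bromide under Pd(PPh3)4 forms the aryl–allyl bond, and mild methanolysis removes the acetate without touching either stereocenter.

**Compound list**
1 | 4-methylphenol (p-cresol) | Cc1ccc(O)cc1 | starting material
2 | 2,6-dibromo-4-methylphenol | Cc1cc(Br)c(O)c(Br)c1 | intermediate
3 | 2,6-dibromo-4-(dibromomethyl)phenol | BrC(Br)c1cc(Br)c(O)c(Br)c1 | intermediate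
4 | 3,5-dibromo-4-hydroxybenzaldehyde | O=Cc1cc(Br)c(O)c(Br)c1 | intermediate
5 | 4-hydroxy-3,5-dimethoxybenzaldehyde (syringaldehyde) | COc1cc(C=O)cc(OC)c1O | intermediate
6 | 4-formyl-2,6-dimethoxyphenyl acetate | CC(=O)Oc1c(OC)cc(C=O)cc1OC | intermediate
7 | (E)-N'-(4-acetoxy-3,5-dimethoxybenzylidene)-2-(trifluoromethyl)benzenesulfonohydrazide | CC(=O)Oc1c(OC)cc(/C=N/NS(=O)(=O)c2ccccc2C(F)(F)F)cc1OC | intermediate
8 | benzene-1,2-diol (catechol) | Oc1ccccc1O | starting material
9 | 1,1-dimethoxyethane | CC(OC)OC | starting material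
10 | 2-methyl-1,3-benzodioxole | CC1Oc2ccccc2O1 | intermediate
11 | (2-methyl-1,3-benzodioxol-4-yl)lithium (racemic) | [Li]c1cccc2OC(C)Oc12 | intermediate
12 | dimethyl (2-methyl-1,3-benzodioxol-4-yl)boronate (racemic) | COB(OC)c1cccc2OC(C)Oc12 | intermediate
13 | 2-methyl-1,3-benzodioxol-4-ol (racemic; present in the flask as its sodium phenolate) | Oc1cccc2OC(C)Oc12 | intermediate
14 | 4-methoxy-2-methyl-1,3-benzodioxole (racemic) | COc1cccc2OC(C)Oc12 | intermediate
15 | 4-(diazomethyl)-2,6-dimethoxyphenyl acetate | CC(=O)Oc1c(OC)cc(C=[N+]=[N-])cc1OC | intermediate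
16 | 4-[(2R,3R)-5-methoxy-3-methyl-2,3-dihydro-1,4-benzodioxin-2-yl]-2,6-dimethoxyphenyl acetate | COc1cccc2O[C@H](c3cc(OC)c(OC(C)=O)c(OC)c3)[C@@H](C)Oc12 | intermediate
17 | allyl bromide (3-bromoprop-1-ene) | C=CCBr | starting material
18 | 4-[(2R,3R)-5-methoxy-3-methyl-7-(4,4,5,5-tetramethyl-1,3,2-dioxaborolan-2-yl)-2,3-dihydro-1,4-benzodioxin-2-yl]-2,6-dimethoxyphenyl acetate | COc1cc(B3OC(C)(C)C(C)(C)O3)cc2O[C@H](c3cc(OC)c(OC(C)=O)c(OC)c3)[C@@H](C)Oc12 | intermediate
19 | 4-[(2R,3R)-7-allyl-5-methoxy-3-methyl-2,3-dihydro-1,4-benzodioxin-2-yl]-2,6-dimethoxyphenyl acetate | COc1cc(CC=C)cc2O[C@H](c3cc(OC)c(OC(C)=O)c(OC)c3)[C@@H](C)Oc12 | intermediate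
20 | 4-[(2R,3R)-7-allyl-5-methoxy-3-methyl-2,3-dihydro-1,4-benzodioxin-2-yl]-2,6-dimethoxyphenol | C=CCc1cc(OC)c2c(c1)O[C@H](c1cc(OC)c(O)c(OC)c1)[C@@H](C)O2 | target

**Step count and risk**
Total steps: 8. Longest linear sequence: 6 (steps 1, 2, 3, 4, 7, 8, from p-cresol).

Step 7 is the most likely to fail. The carbene may attack O3 and give the regioisomer, may dimerise to the stilbene or azine, or may functionalise the electron-rich arene. Enantioselectivity is lost if the ylide leaves the metal before C–C bond formation. The fallback uses known chemistry; it sets out from 14 and 5 and comes back at 16. Acetal 14 is hydrolysed (TFA/H2O, 60 °C) to 3-methoxybenzene-1,2-diol F1. Aldehyde 5 is converted by Wittig olefination (EtPPh3Br, KOtBu, THF) to 2,6-dimethoxy-4-(prop-1-en-1-yl)phenol F2, whose alkene geometry is irrelevant. Oxidative cross-coupling of F1 and F2 with Ag2O (benzene/acetone, rt) is the classical biomimetic catechol/propenylphenol route to this ring system and gives racemic trans-4-(5-methoxy-3-methyl-2,3-dihydro-1,4-benzodioxin-2-yl)-2,6-dimethoxyphenol F3. Preparative chiral SFC, which also removes any regioisomer, gives 4-[(2R,3R)-5-methoxy-3-methyl-2,3-dihydro-1,4-benzodioxin-2-yl]-2,6-dimethoxyphenol F4, and Ac2O/pyridine gives 16.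

Step 8 is the second risk. Metal hydrides may move the double bond into conjugation, some borylation may occur at C8, and the phenol may be O-allylated if the acetate is lost before the allyl bromide is removed. The fallback installs a halogen handle before the ring expansion and reverses the coupling polarity; it sets out from 10 and comes back at 19, then 20. Acetal 10 is brominated para to oxygen (NBS, MeCN, 0 °C) to 5-bromo-2-methyl-1,3-benzodioxole F5. Borylation with [Ir(OMe)(cod)]2/dtbpy/B2pin2 at the only C–H not ortho to bromine gives 2-(6-bromo-2-methyl-1,3-benzodioxol-4-yl)-4,4,5,5-tetramethyl-1,3,2-dioxaborolane F6. Oxidation (H2O2, NaOH) gives 6-bromo-2-methyl-1,3-benzodioxol-4-ol F7, and methylation (MeI, K2CO3, acetone) gives 6-bromo-4-methoxy-2-methyl-1,3-benzodioxole F8. Ring expansion of F8 with 7 under the step 7 conditions gives 4-[(2R,3R)-7-bromo-5-methoxy-3-methyl-2,3-dihydro-1,4-benzodioxin-2-yl]-2,6-dimethoxyphenyl acetate F9. Suzuki–Miyaura coupling of F9 with potassium allyltrifluoroborate (PdCl2(dppf), Cs2CO3, THF/H2O, 70 °C) gives 19, and K2CO3/MeOH gives 20.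

Step 6 is the third risk. The alkyllithium may open the acetal instead of lithiating the ring, and methylation in the telescoped pot may be incomplete. The fallback replaces lithiation by catalytic C–H borylation and isolates the phenol; it sets out from 10 and comes back at 13, then 14. Borylation of 10 with [Ir(OMe)(cod)]2/dtbpy/B2pin2 (THF, 80 °C), which favours the C–H ortho to the dioxole oxygen, gives 4,4,5,5-tetramethyl-2-(2-methyl-1,3-benzodioxol-4-yl)-1,3,2-dioxaborolane F10. Oxidation (H2O2, NaOH) gives 13 as the isolated phenol, and MeI/K2CO3 in acetone gives 14.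

**Further compounds**
F1 | step 7 | 3-methoxybenzene-1,2-diol | COc1cccc(O)c1O
F2 | step 7 | 2,6-dimethoxy-4-(prop-1-en-1-yl)phenol (E/Z mixture) | CC=Cc1cc(OC)c(O)c(OC)c1
F3 | step 7 | racemic trans-4-(5-methoxy-3-methyl-2,3-dihydro-1,4-benzodioxin-2-yl)-2,6-dimethoxyphenol | COc1cccc2O[C@H](c3cc(OC)c(O)c(OC)c3)[C@@H](C)Oc12.COc1cccc2O[C@@H](c3cc(OC)c(O)c(OC)c3)[C@H](C)Oc12
F4 | step 7 | 4-[(2R,3R)-5-methoxy-3-methyl-2,3-dihydro-1,4-benzodioxin-2-yl]-2,6-dimethoxyphenol | COc1cccc2O[C@H](c3cc(OC)c(O)c(OC)c3)[C@@H](C)Oc12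
F5 | step 8 | 5-bromo-2-methyl-1,3-benzodioxole | CC1Oc2ccc(Br)cc2O1
F6 | step 8 | 2-(6-bromo-2-methyl-1,3-benzodioxol-4-yl)-4,4,5,5-tetramethyl-1,3,2-dioxaborolane (racemic) | CC1Oc2cc(Br)cc(B3OC(C)(C)C(C)(C)O3)c2O1
F7 | step 8 | 6-bromo-2-methyl-1,3-benzodioxol-4-ol (racemic) | CC1Oc2cc(Br)cc(O)c2O1
F8 | step 8 | 6-bromo-4-methoxy-2-methyl-1,3-benzodioxole (racemic) | COc1cc(Br)cc2OC(C)Oc12
F9 | step 8 | 4-[(2R,3R)-7-bromo-5-methoxy-3-methyl-2,3-dihydro-1,4-benzodioxin-2-yl]-2,6-dimethoxyphenyl acetate | COc1cc(Br)cc2O[C@H](c3cc(OC)c(OC(C)=O)c(OC)c3)[C@@H](C)Oc12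
F10 | step 6 | 4,4,5,5-tetramethyl-2-(2-methyl-1,3-benzodioxol-4-yl)-1,3,2-dioxaborolane (racemic) | CC1Oc2cccc(B3OC(C)(C)C(C)(C)O3)c2O1
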